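**Plan**

- Quinone ring numbering: C1(=O), C2(OMe), C3(OAr), C4(=O), C5 and C6 (prenyl). Retrosynthetic cuts: the two aryl O–Si bonds; the C2–OMe bond, leading back to a C2-symmetric 2,3-bis(aryloxy)quinone whose extra aryloxy group is a sacrificial leaving group; the ring bond C1–C6 (6π closure of a dienylketene) and C4–C5 (vinyllithium addition to a squarate C=O); the two squarate C–OAr bonds; the vinyl C–I bond and the two propargylic C–C bonds.
- Forward: acetylene + 2 prenyl bromide → diprenylacetylene → (E)-vinyl iodide; protected phloroglucinol ester + squaryl dichloride → bis(aryl) squarate; vinyllithium addition → 4-alkenyl-4-hydroxycyclobutenone; thermolysis builds the hexasubstituted ring as a hydroquinone, oxidized in the same pot; one aryloxy is exchanged for methoxide; desilylation.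
- Enabling feature: the four contiguous oxygen-bearing ring carbons C1–C4 are a masked squaric acid four-membered ring, and the adjacent prenylated carbons C5/C6 a 1,2-dialkylvinyl unit. The two aryloxy carbons are equivalent in the symmetric quinone, so the carbonyl closed in the key step can be taken as C1, next to the later methoxy carbon.
- Stereochemistry: the target has no stereocentre. The only stereo element is the vinyl geometry (H cis to metal) from syn-hydrozirconation, and it is consumed in the ring closure.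

Key step: step 6

Remark on the chemistry: Ar = 2-(methoxycarbonyl)-3,5-bis(triisopropylsilyloxy)phenyl throughout; compounds 13 and 15 are racemic and lose their stereocentre on aromatization.

**Route**

Step 1
Reactants: 1 acetylene; 2 1-bromo-3-methylbut-2-ene (prenyl bromide, 2.1 equiv)
Product: 4 2,9-dimethyldeca-2,8-dien-5-yne, via ethynediylbis(magnesium bromide) 3 (not isolated)
Conditions: EtMgBr (2.05 equiv), THF, 0 → 50 °C; then CuCl (10 mol %), 2, 50 °C
Reagents that add atoms: none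
Why: The acetylene bis-Grignard (Iotsitch reagent) undergoes Cu(I)-catalysed allylic substitution twice at the primary carbon of prenyl bromide, which should give the symmetric skipped dienyne.

Step 2
Reactants: 4 2,9-dimethyldeca-2,8-dien-5-yne
Product: 6 (5E)-5-iodo-2,9-dimethyldeca-2,5,8-triene, via alkenylzirconocene chloride 5 (not isolated)
Conditions: Cp2Zr(H)Cl (1.1 equiv), THF, rt; then I2, 0 °C
Reagents that add atoms: iodine, II
Why: Schwartz hydrozirconation adds H–Zr syn to the alkyne in preference to the trisubstituted alkenes (no regiochemical issue, the alkyne is symmetric), and iododezirconation with retention should give the iodide with H cis to I.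

Step 3
Reactants: 7 methyl 2,4,6-trihydroxybenzoate
Product: 8 methyl 2-hydroxy-4,6-bis(triisopropylsilyloxy)benzoate (ArOH)
Conditions: TIPSCl (2.1 equiv), imidazole, DMF, 0 °C → rt
Reagents that add atoms: triisopropylsilyl chloride, CC(C)[Si](Cl)(C(C)C)C(C)C
Why: Silyl ether formation should stop after two hydroxyls because the remaining ortho hydroxyl is hydrogen-bonded to the ester carbonyl and hindered.

Step 4
Reactants: 9 3,4-dichlorocyclobut-3-ene-1,2-dione (squaryl dichloride); 8 ArOH (2.05 equiv)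
Product: 11 3,4-bis(ArO)cyclobut-3-ene-1,2-dione, via 3-chloro-4-aryloxycyclobutenedione 10 (not isolated)
Conditions: Et3N (2.2 equiv), CH2Cl2, −20 °C → rt
Reagents that add atoms: none
Why: Two successive addition–elimination reactions (vinylogous acyl substitution) of the phenoxide on the vinylogous acid chloride should give the C2-symmetric diaryl squarate.

Step 5
Reactants: 6 (5E)-5-iodo-2,9-dimethyldeca-2,5,8-triene; 11 3,4-bis(ArO)cyclobut-3-ene-1,2-dione
Product: 13 (±)-2,3-bis(ArO)-4-hydroxy-4-[(5E)-2,9-dimethyldeca-2,5,8-trien-5-yl]cyclobut-2-en-1-one, via alkenyllithium 12 (not isolated)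
Conditions: t-BuLi (2.0 equiv), Et2O, −78 °C; cannulated into 11, THF, −78 °C; aq. NH4Cl at −78 °C
Reagents that add atoms: none
Why: Lithium–iodine exchange with retention, then 1,2-addition of the vinyllithium to a squarate carbonyl (first stage of the Moore–Liebeskind sequence), should give a single adduct because the two carbonyls of 11 are equivalent and the 2,6-disubstituted benzoates are inert at −78 °C.

Step 6
Reactants: 13 (±)-2,3-bis(ArO)-4-hydroxy-4-[(5E)-2,9-dimethyldeca-2,5,8-trien-5-yl]cyclobut-2-en-1-one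
Product: 17 2,3-bis(ArO)-5,6-bis(3-methylbut-2-en-1-yl)cyclohexa-2,5-diene-1,4-dione, via dienylketene 14 (not isolated), via cyclohexadienone 15 (not isolated), via hydroquinone 16 (not isolated)
Conditions: degassed PhMe, 110 °C, Ar; then Ag2O (2 equiv), MgSO4, rt, same pot
Reagents that add atoms: none
Why: Heating opens the cyclobutenone by 4π-conrotatory cleavage of the C(=O)–C(OH) bond, with the hydroxyl rotating outward (torquoselectivity of a donor), so the alkenyl group turns inward and lies cis to the ketene in 14. A thermal 6π-disrotatory electrocyclization then joins the ketene carbon to the hydrogen-bearing vinyl terminus to give 15, which enolizes to the fully substituted hydroquinone 16, and Ag2O oxidizes this to quinone 17. The closest known reaction type is the Moore–Liebeskind ring expansion of squarate-derived 4-alkenyl-4-hydroxycyclobutenones to hydroquinones and quinones. One six-membered carbocycle is closed, by a pericyclic 6π electrocyclization driven by aromatization, and no stereocentre survives because the carbinol carbon of 13 and the sp3 CH of 15 both become sp2. The step needs inward rotation of the alkenyl group and closure at the vinyl terminus without trapping of the ketene; the first is secured by the outward preference of OH, the second by the vinyl geometry (H, not a prenyl CH2, points into the forming ring) and by neutral, anhydrous conditions. The symmetry of 11 removes any regiochemical question, and the prenyl double bonds are insulated by CH2 groups from the pericyclic array.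

Step 7
Reactants: 17 2,3-bis(ArO)-5,6-bis(3-methylbut-2-en-1-yl)cyclohexa-2,5-diene-1,4-dione
Product: 18 2-(ArO)-3-methoxy-5,6-bis(3-methylbut-2-en-1-yl)cyclohexa-2,5-diene-1,4-dione
Conditions: NaOMe (1.0 equiv), THF/MeOH (20:1), −78 → −40 °C; AcOH quench
Reagents that add atoms: sodium methoxide, C[O-].[Na+]
Why: Nucleophilic vinylic substitution (addition–elimination, vinylogous transesterification) should expel the better nucleofuge aryloxide; the two aryloxy sites are equivalent, and the methoxy product is a less electrophilic vinylogous ester, so one equivalent of methoxide should stop at mono-exchange.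

Step 8
Reactants: 18 2-(ArO)-3-methoxy-5,6-bis(3-methylbut-2-en-1-yl)cyclohexa-2,5-diene-1,4-dione
Product: 19 atrovirinone
Conditions: HF·pyridine, THF/pyridine, 0 °C → rt
Reagents that add atoms: none
Why: Fluoride-driven cleavage of the two aryl silyl ethers (desilylation) should leave the quinone, the aryl–O–quinone link, the methyl ester and the prenyl groups untouched, since no nucleophilic alcohol or strong acid is present.

**Compound list**

1 | acetylene | C#C | starting material
2 | 1-bromo-3-methylbut-2-ene (prenyl bromide) | CC(C)=CCBr | starting material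
3 | ethynediylbis(magnesium bromide) | Br[Mg]C#C[Mg]Br | intermediate
4 | 2,9-dimethyldeca-2,8-dien-5-yne | CC(C)=CCC#CCC=C(C)C | intermediate
5 | chloro[(5E)-2,9-dimethyldeca-2,5,8-trien-5-yl]zirconocene (Zr cis to vinyl H; Cp drawn σ-bonded) | CC(C)=CC/C(=C\CC=C(C)C)[Zr](Cl)(C1C=CC=C1)C1C=CC=C1 | intermediate
6 | (5E)-5-iodo-2,9-dimethyldeca-2,5,8-triene | CC(C)=CC/C(I)=C\CC=C(C)C | intermediate
7 | methyl 2,4,6-trihydroxybenzoate | COC(=O)c1c(O)cc(O)cc1O | starting material
8 | methyl 2-hydroxy-4,6-bis(triisopropylsilyloxy)benzoate (ArOH) | COC(=O)c1c(O)cc(O[Si](C(C)C)(C(C)C)C(C)C)cc1O[Si](C(C)C)(C(C)C)C(C)C | intermediate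
9 | 3,4-dichlorocyclobut-3-ene-1,2-dione (squaryl dichloride) | O=C1C(=O)C(Cl)=C1Cl | starting material
10 | 3-chloro-4-(ArO)cyclobut-3-ene-1,2-dione | O=C1C(=O)C(Cl)=C1Oc1cc(O[Si](C(C)C)(C(C)C)C(C)C)cc(O[Si](C(C)C)(C(C)C)C(C)C)c1C(=O)OC | intermediate
11 | 3,4-bis(ArO)cyclobut-3-ene-1,2-dione | O=C1C(=O)C(Oc2cc(O[Si](C(C)C)(C(C)C)C(C)C)cc(O[Si](C(C)C)(C(C)C)C(C)C)c2C(=O)OC)=C1Oc1cc(O[Si](C(C)C)(C(C)C)C(C)C)cc(O[Si](C(C)C)(C(C)C)C(C)C)c1C(=O)OC | intermediate
12 | [(5Z)-2,9-dimethyldeca-2,5,8-trien-5-yl]lithium (Li cis to vinyl H, same geometry as 6) | CC(C)=CC/C([Li])=C\CC=C(C)C | intermediate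
13 | (±)-2,3-bis(ArO)-4-hydroxy-4-[(5E)-2,9-dimethyldeca-2,5,8-trien-5-yl]cyclobut-2-en-1-one | O=C1C(Oc2cc(O[Si](C(C)C)(C(C)C)C(C)C)cc(O[Si](C(C)C)(C(C)C)C(C)C)c2C(=O)OC)=C(Oc2cc(O[Si](C(C)C)(C(C)C)C(C)C)cc(O[Si](C(C)C)(C(C)C)C(C)C)c2C(=O)OC)C1(O)/C(CC=C(C)C)=C/CC=C(C)C | intermediate
14 | (3Z,5E)-2,3-bis(ArO)-4-hydroxy-9-methyl-5-(3-methylbut-2-en-1-yl)deca-1,3,5,8-tetraen-1-one (dienylketene) | O=C=C(Oc1cc(O[Si](C(C)C)(C(C)C)C(C)C)cc(O[Si](C(C)C)(C(C)C)C(C)C)c1C(=O)OC)/C(Oc1cc(O[Si](C(C)C)(C(C)C)C(C)C)cc(O[Si](C(C)C)(C(C)C)C(C)C)c1C(=O)OC)=C(O)\C(CC=C(C)C)=C\CC=C(C)C | intermediate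
15 | (±)-2,3-bis(ArO)-4-hydroxy-5,6-bis(3-methylbut-2-en-1-yl)cyclohexa-2,4-dien-1-one | O=C1C(Oc2cc(O[Si](C(C)C)(C(C)C)C(C)C)cc(O[Si](C(C)C)(C(C)C)C(C)C)c2C(=O)OC)=C(Oc2cc(O[Si](C(C)C)(C(C)C)C(C)C)cc(O[Si](C(C)C)(C(C)C)C(C)C)c2C(=O)OC)C(O)=C(CC=C(C)C)C1CC=C(C)C | intermediate
16 | 2,3-bis(ArO)-5,6-bis(3-methylbut-2-en-1-yl)benzene-1,4-diol | Oc1c(Oc2cc(O[Si](C(C)C)(C(C)C)C(C)C)cc(O[Si](C(C)C)(C(C)C)C(C)C)c2C(=O)OC)c(Oc2cc(O[Si](C(C)C)(C(C)C)C(C)C)cc(O[Si](C(C)C)(C(C)C)C(C)C)c2C(=O)OC)c(O)c(CC=C(C)C)c1CC=C(C)C | intermediate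
17 | 2,3-bis(ArO)-5,6-bis(3-methylbut-2-en-1-yl)cyclohexa-2,5-diene-1,4-dione | O=C1C(Oc2cc(O[Si](C(C)C)(C(C)C)C(C)C)cc(O[Si](C(C)C)(C(C)C)C(C)C)c2C(=O)OC)=C(Oc2cc(O[Si](C(C)C)(C(C)C)C(C)C)cc(O[Si](C(C)C)(C(C)C)C(C)C)c2C(=O)OC)C(=O)C(CC=C(C)C)=C1CC=C(C)C | intermediate
18 | 2-(ArO)-3-methoxy-5,6-bis(3-methylbut-2-en-1-yl)cyclohexa-2,5-diene-1,4-dione | COC1=C(Oc2cc(O[Si](C(C)C)(C(C)C)C(C)C)cc(O[Si](C(C)C)(C(C)C)C(C)C)c2C(=O)OC)C(=O)C(CC=C(C)C)=C(CC=C(C)C)C1=O | intermediate
19 | atrovirinone, methyl 2,4-dihydroxy-6-{[2-methoxy-4,5-bis(3-methylbut-2-en-1-yl)-3,6-dioxocyclohexa-1,4-dien-1-yl]oxy}benzoate | COC(=O)c1c(O)cc(O)cc1OC1=C(OC)C(=O)C(CC=C(C)C)=C(CC=C(C)C)C1=O | target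

**Step count**

Total steps: 8. Longest linear sequence: 6 steps (1 → 2 → 5 → 6 → 7 → 8, or 3 → 4 → 5 → 6 → 7 → 8).

**Steps most likely to fail**

Step 5. The vinyllithium may attack an aryloxy-bearing ring carbon (conjugate addition–elimination with loss of aryloxide) or add twice, instead of adding once to a carbonyl of the highly electrophilic diaryl squarate. Fallback: the ring is built on dimethyl squarate and the aryl ether is attached afterwards. It sets out from iodide 6 (as alkenyllithium 12) and commercial dimethyl squarate. 1,2-Addition at −78 °C should give (±)-4-hydroxy-2,3-dimethoxy-4-[(5E)-2,9-dimethyldeca-2,5,8-trien-5-yl]cyclobut-2-en-1-one F1. Thermolysis in toluene should give 2,3-dimethoxy-5,6-bis(3-methylbut-2-en-1-yl)benzene-1,4-diol F2, and Ag2O oxidation 2,3-dimethoxy-5,6-bis(3-methylbut-2-en-1-yl)cyclohexa-2,5-diene-1,4-dione F3. Vinylogous saponification with one equivalent of NaOH (THF/H2O, 0 °C) should stop at 2-hydroxy-3-methoxy-5,6-bis(3-methylbut-2-en-1-yl)cyclohexa-2,5-diene-1,4-dione F4, because the product is an anion. Oxalyl chloride with catalytic DMF should give 2-chloro-3-methoxy-5,6-bis(3-methylbut-2-en-1-yl)cyclohexa-2,5-diene-1,4-dione F5. Phenol 8 with Cs2CO3 in MeCN should then displace chloride; attack at the methoxy carbon is non-productive, since aryloxide leaves again faster than methoxide. The fallback comes back to the route at 18.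

Step 7. The exchange may run on to the dimethoxyquinone, or the base may isomerize the prenylquinone through deprotonation of a ring-bound CH2. Fallback: the methoxy group is installed before the ring is built, so no exchange on the quinone is needed. It sets out from intermediate 10, made from 9 and one equivalent of 8 at −40 °C. MeOH/Et3N should give 3-(ArO)-4-methoxycyclobut-3-ene-1,2-dione F6. Alkenyllithium 12 is expected to add mainly to the carbonyl next to the methoxy-bearing carbon, giving (±)-2-(ArO)-4-hydroxy-3-methoxy-4-[(5E)-2,9-dimethyldeca-2,5,8-trien-5-yl]cyclobut-2-en-1-one F7. The regioisomeric adduct (±)-3-(ArO)-4-hydroxy-2-methoxy-4-[(5E)-2,9-dimethyldeca-2,5,8-trien-5-yl]cyclobut-2-en-1-one F8 would be the minor one. Both should ring-expand in hot toluene to the same 2-(ArO)-3-methoxy-5,6-bis(3-methylbut-2-en-1-yl)benzene-1,4-diol F9, which Ag2O oxidizes. The fallback comes back to the route at 18.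

Step 1. The copper acetylide may attack the tertiary (γ) end of the prenyl halide, giving reversed-prenyl isomers that are hard to separate, and the poorly soluble bis-Grignard may be alkylated only once. Fallback: copper-free stepwise alkylation of lithium acetylides, which displace the primary allylic bromide directly. It sets out from 2 and commercial ethynyltrimethylsilane. n-BuLi in THF/DMPU, then 2, should give trimethyl(5-methylhex-4-en-1-yn-1-yl)silane F10. K2CO3/MeOH should give 5-methylhex-4-en-1-yne F11. n-BuLi in THF/DMPU, then 2, comes back to the route at 4.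

Further compounds
F1 | step 5 | (±)-4-hydroxy-2,3-dimethoxy-4-[(5E)-2,9-dimethyldeca-2,5,8-trien-5-yl]cyclobut-2-en-1-one | COC1=C(OC)C(O)(/C(CC=C(C)C)=C/CC=C(C)C)C1=O
F2 | step 5 | 2,3-dimethoxy-5,6-bis(3-methylbut-2-en-1-yl)benzene-1,4-diol | COc1c(OC)c(O)c(CC=C(C)C)c(CC=C(C)C)c1O
F3 | step 5 | 2,3-dimethoxy-5,6-bis(3-methylbut-2-en-1-yl)cyclohexa-2,5-diene-1,4-dione | COC1=C(OC)C(=O)C(CC=C(C)C)=C(CC=C(C)C)C1=O
F4 | step 5 | 2-hydroxy-3-methoxy-5,6-bis(3-methylbut-2-en-1-yl)cyclohexa-2,5-diene-1,4-dione | COC1=C(O)C(=O)C(CC=C(C)C)=C(CC=C(C)C)C1=O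
F5 | step 5 | 2-chloro-3-methoxy-5,6-bis(3-methylbut-2-en-1-yl)cyclohexa-2,5-diene-1,4-dione | COC1=C(Cl)C(=O)C(CC=C(C)C)=C(CC=C(C)C)C1=O
F6 | step 7 | 3-(ArO)-4-methoxycyclobut-3-ene-1,2-dione | COC1=C(Oc2cc(O[Si](C(C)C)(C(C)C)C(C)C)cc(O[Si](C(C)C)(C(C)C)C(C)C)c2C(=O)OC)C(=O)C1=O
F7 | step 7 | (±)-2-(ArO)-4-hydroxy-3-methoxy-4-[(5E)-2,9-dimethyldeca-2,5,8-trien-5-yl]cyclobut-2-en-1-one | COC1=C(Oc2cc(O[Si](C(C)C)(C(C)C)C(C)C)cc(O[Si](C(C)C)(C(C)C)C(C)C)c2C(=O)OC)C(=O)C1(O)/C(CC=C(C)C)=C/CC=C(C)C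
F8 | step 7 | (±)-3-(ArO)-4-hydroxy-2-methoxy-4-[(5E)-2,9-dimethyldeca-2,5,8-trien-5-yl]cyclobut-2-en-1-one | COC1=C(Oc2cc(O[Si](C(C)C)(C(C)C)C(C)C)cc(O[Si](C(C)C)(C(C)C)C(C)C)c2C(=O)OC)C(O)(/C(CC=C(C)C)=C/CC=C(C)C)C1=O
F9 | step 7 | 2-(ArO)-3-methoxy-5,6-bis(3-methylbut-2-en-1-yl)benzene-1,4-diol | COc1c(Oc2cc(O[Si](C(C)C)(C(C)C)C(C)C)cc(O[Si](C(C)C)(C(C)C)C(C)C)c2C(=O)OC)c(O)c(CC=C(C)C)c(CC=C(C)C)c1O
F10 | step 1 | trimethyl(5-methylhex-4-en-1-yn-1-yl)silane | CC(C)=CCC#C[Si](C)(C)C
F11 | step 1 | 5-methylhex-4-en-1-yne | CC(C)=CCC#C
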